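The target is disconnected at the two diarylmethane CH2 carbons on ring A, at C2 and C6 on either side of the bridge-bearing C1, cutting each from the ipso carbon of its 4-hydroxyphenyl ring. A twofold palladium-catalysed Suzuki–Miyaura coupling of a ring A bis(benzylic methyl carbonate) with 4-(benzyloxy)phenylboronic acid should form both CH2–aryl bonds in one operation, with the boron position fixing the para oxygenation. The precursor is the fully assembled, benzyl-protected bibenzyl carrying CH2OCO2Me groups at C2 and C6 of ring A. It is reached from a ring A 2,6-dibromostyrene by hydroboration/B-alkyl Suzuki union with the ring B bromide, double lithiation–formylation, reduction and acylation. Global hydrogenolysis then frees the five phenols.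

Key step: step 11

Remark: ring A is the methoxy-bearing ring (C1 carries the CH2CH2 bridge, C2 and C6 the benzylic carbons, C3 the oxygen that ends as a free phenol, C5 the methoxy group); ring B is the other bibenzyl ring; the target has no stereocentre.
Remark: the ring A bromines are introduced on the benzaldehyde, before the bibenzyl exists, because ring A is then the only oxygen-activated arene present; brominating the assembled bibenzyl would have to distinguish ring A from two further alkoxy-substituted rings.

Step 1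
Reactants: 1 3-hydroxy-5-methoxybenzaldehyde
Product: 2 3-(benzyloxy)-5-methoxybenzaldehyde
Conditions: BnBr, K2CO3, DMF, rt
Reagents that add atoms: benzyl bromide, BrCc1ccccc1
Why: Williamson etherification of the phenoxide with benzyl bromide is routine and leaves the aldehyde and the aryl methyl ether untouched.

Step 2
Reactants: 2 3-(benzyloxy)-5-methoxybenzaldehyde
Product: 3 3-(benzyloxy)-2,6-dibromo-5-methoxybenzaldehyde
Conditions: Br2 (2.2 equiv), NaOAc, AcOH, rt
Reagents that add atoms: bromine, BrBr
Why: Electrophilic aromatic bromination should go to C2 and C6, each ortho to one ether oxygen and para to the other, whereas C4 is crowded between both alkoxy groups and the benzyl phenyl ring is unactivated.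

Step 3
Reactants: 3 3-(benzyloxy)-2,6-dibromo-5-methoxybenzaldehyde
Product: 4 1-(benzyloxy)-2,4-dibromo-5-methoxy-3-vinylbenzene (the ring A 2,6-dibromostyrene)
Conditions: Ph3PCH3Br, KOtBu, THF, 0 °C to rt
Reagents that add atoms: methyltriphenylphosphonium bromide, C[P+](c1ccccc1)(c1ccccc1)c1ccccc1.[Br-]
Why: Wittig methylenation with the small unstabilised ylide should tolerate the two ortho bromines and does not touch aryl bromides or ethers.

Step 4
Reactants: 5 4-bromo-2-hydroxybenzaldehyde
Product: 6 2-(benzyloxy)-4-bromobenzaldehyde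
Conditions: BnBr, K2CO3, DMF, rt
Reagents that add atoms: benzyl bromide, BrCc1ccccc1
Why: Williamson etherification of the salicylaldehyde phenoxide is straightforward and keeps the aldehyde and the aryl bromide.

Step 5
Reactants: 6 2-(benzyloxy)-4-bromobenzaldehyde; 7 1-(benzyloxy)-4-bromobenzene
Product: 9 [2-(benzyloxy)-4-bromophenyl][4-(benzyloxy)phenyl]methanol (racemic), via 4-(benzyloxy)phenylmagnesium bromide 8 (not isolated)
Conditions: 7, Mg, THF, rt to 40 °C; then 6, THF, 0 °C; then H2O
Reagents that add atoms: none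
Why: Grignard addition of the arylmagnesium bromide to the aldehyde should give the racemic diarylmethanol, whose single stereocentre is erased in step 6, and the aryl bromide of 6 is inert to an aryl Grignard reagent at 0 °C.

Step 6
Reactants: 9 [2-(benzyloxy)-4-bromophenyl][4-(benzyloxy)phenyl]methanol (racemic)
Product: 10 2-(benzyloxy)-1-[4-(benzyloxy)benzyl]-4-bromobenzene
Conditions: Et3SiH, TFA, CH2Cl2, 0 °C
Reagents that add atoms: none
Why: Ionic hydrogenation should work because TFA ionises the benzhydrol to a cation stabilised by an ortho and a para alkoxy group and triethylsilane delivers hydride, while benzyl ethers and the aryl bromide survive these mild conditions.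

Step 7
Reactants: 4 1-(benzyloxy)-2,4-dibromo-5-methoxy-3-vinylbenzene; 10 2-(benzyloxy)-1-[4-(benzyloxy)benzyl]-4-bromobenzene
Product: 12 1-(benzyloxy)-3-{2-[3-(benzyloxy)-4-[4-(benzyloxy)benzyl]phenyl]ethyl}-2,4-dibromo-5-methoxybenzene (ring A 2,6-dibromo bibenzyl), via B-(2-arylethyl)-9-BBN adduct 11 (not isolated)
Conditions: 9-BBN, THF, 0 °C to rt; then 10, PdCl2(dppf) (5 mol%), aq. K3PO4, DMF, 50 °C
Reagents that add atoms: none
Why: Anti-Markovnikov hydroboration of the styrene followed by B-alkyl Suzuki–Miyaura coupling should join the primary alkylborane to the unhindered ring B bromide, because the two ring A bromides, each flanked by two ortho substituents on an electron-rich ring, undergo oxidative addition much more slowly.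

Step 8
Reactants: 12 ring A 2,6-dibromo bibenzyl
Product: 14 4-(benzyloxy)-2-{2-[3-(benzyloxy)-4-[4-(benzyloxy)benzyl]phenyl]ethyl}-6-methoxybenzene-1,3-dicarbaldehyde, via ring A 2,6-dilithio bibenzyl 13 (not isolated)
Conditions: t-BuLi (4.2 equiv), THF, −78 °C; DMF, −78 to 0 °C; then H2O
Reagents that add atoms: N,N-dimethylformamide, CN(C)C=O
Why: Twofold bromine–lithium exchange at −78 °C is faster than deprotonation of the benzylic positions, and formylation of both aryllithium sites with DMF (Bouveault-type aldehyde synthesis) should give the dialdehyde on aqueous work-up.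

Step 9
Reactants: 14 ring A 2,6-dialdehyde
Product: 15 {4-(benzyloxy)-2-{2-[3-(benzyloxy)-4-[4-(benzyloxy)benzyl]phenyl]ethyl}-6-methoxy-1,3-phenylene}dimethanol
Conditions: NaBH4, THF/MeOH, 0 °C
Reagents that add atoms: none
Why: Borohydride reduction converts both aryl aldehydes into primary benzylic alcohols and leaves every ether untouched.

Step 10
Reactants: 15 ring A 2,6-bis(hydroxymethyl) bibenzyl
Product: 16 dimethyl {4-(benzyloxy)-2-{2-[3-(benzyloxy)-4-[4-(benzyloxy)benzyl]phenyl]ethyl}-6-methoxy-1,3-phenylene}bis(methylene) bis(carbonate)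
Conditions: ClCO2Me, pyridine, DMAP (cat.), CH2Cl2, 0 °C
Reagents that add atoms: methyl chloroformate, COC(=O)Cl
Why: Acylation of the two primary alcohols with methyl chloroformate under basic, non-acidic conditions should give the bis(methyl carbonate) without ionising the electron-rich benzylic C–O bonds.

Step 11
Reactants: 16 ring A bis(methyl carbonate); 17 4-(benzyloxy)phenylboronic acid
Product: 18 1-(benzyloxy)-2,4-bis[4-(benzyloxy)benzyl]-3-{2-[3-(benzyloxy)-4-[4-(benzyloxy)benzyl]phenyl]ethyl}-5-methoxybenzene (penta-O-benzyl target)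
Conditions: 17 (3 equiv), Pd(OAc)2 (10 mol%), 1,5-bis(diphenylphosphino)pentane (11 mol%), DMF, 80 °C
Reagents that add atoms: none
Why: Zerovalent palladium, generated from Pd(OAc)2 and the bisphosphine, displaces each benzylic carbonate to give a cationic eta-3 benzyl complex of divalent palladium while the leaving group collapses to CO2 and methoxide. The methoxide turns the boronic acid into a borate that transfers its aryl group to palladium, and reductive elimination joins the benzylic CH2 to the aryl ipso carbon and returns the catalyst. The closest known reaction type is the Suzuki–Miyaura coupling of benzylic carbonates with arylboronic acids, here run twice on one substrate. No ring is closed and no stereocentre is created. The step needs activation of the two benzylic C–O bonds in preference to the five aryl benzyl ether C–O bonds, and aryl transfer only from the boron-bearing carbon; the carbonate leaving groups and the para relationship of boron and benzyloxy in 17 secure both. Both reacting carbons are primary and project out of the crowded plane of ring A, so the flanking substituents at C1, C3 and C5 should slow but not block the ionisation.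

Step 12
Reactants: 18 penta-O-benzyl target
Product: 19 2,4-bis(4-hydroxybenzyl)-3-{2-[3-hydroxy-4-(4-hydroxybenzyl)phenyl]ethyl}-5-methoxyphenol (CNP0207338.0)
Conditions: H2 (1 atm), 10% Pd/C, EtOAc/MeOH, rt
Reagents that add atoms: none
Why: Catalytic hydrogenolysis cleaves the five aryl benzyl ether C–O bonds, while the diarylmethane and bibenzyl C–C bonds and the aryl methyl ether are stable under these conditions.

Compound list
1 | 3-hydroxy-5-methoxybenzaldehyde | COc1cc(O)cc(C=O)c1 | starting material
2 | 3-(benzyloxy)-5-methoxybenzaldehyde | COc1cc(OCc2ccccc2)cc(C=O)c1 | intermediate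
3 | 3-(benzyloxy)-2,6-dibromo-5-methoxybenzaldehyde | COc1cc(OCc2ccccc2)c(Br)c(C=O)c1Br | intermediate
4 | 1-(benzyloxy)-2,4-dibromo-5-methoxy-3-vinylbenzene | COc1cc(OCc2ccccc2)c(Br)c(C=C)c1Br | intermediate
5 | 4-bromo-2-hydroxybenzaldehyde | O=Cc1ccc(Br)cc1O | starting material
6 | 2-(benzyloxy)-4-bromobenzaldehyde | O=Cc1ccc(Br)cc1OCc1ccccc1 | intermediate
7 | 1-(benzyloxy)-4-bromobenzene | Brc1ccc(OCc2ccccc2)cc1 | starting material
8 | 4-(benzyloxy)phenylmagnesium bromide | Br[Mg]c1ccc(OCc2ccccc2)cc1 | intermediate (not isolated)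
9 | [2-(benzyloxy)-4-bromophenyl][4-(benzyloxy)phenyl]methanol, racemic | OC(c1ccc(OCc2ccccc2)cc1)c1ccc(Br)cc1OCc1ccccc1 | intermediate
10 | 2-(benzyloxy)-1-[4-(benzyloxy)benzyl]-4-bromobenzene | Brc1ccc(Cc2ccc(OCc3ccccc3)cc2)c(OCc2ccccc2)c1 | intermediate
11 | 9-{2-[3-(benzyloxy)-2,6-dibromo-5-methoxyphenyl]ethyl}-9-borabicyclo[3.3.1]nonane | COc1cc(OCc2ccccc2)c(Br)c(CCB2C3CCCC2CCC3)c1Br | intermediate (not isolated)
12 | 1-(benzyloxy)-3-{2-[3-(benzyloxy)-4-[4-(benzyloxy)benzyl]phenyl]ethyl}-2,4-dibromo-5-methoxybenzene | COc1cc(OCc2ccccc2)c(Br)c(CCc2ccc(Cc3ccc(OCc4ccccc4)cc3)c(OCc3ccccc3)c2)c1Br | intermediate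
13 | ring A 2,6-dilithio analogue of 12 | COc1cc(OCc2ccccc2)c([Li])c(CCc2ccc(Cc3ccc(OCc4ccccc4)cc3)c(OCc3ccccc3)c2)c1[Li] | intermediate (not isolated)
14 | 4-(benzyloxy)-2-{2-[3-(benzyloxy)-4-[4-(benzyloxy)benzyl]phenyl]ethyl}-6-methoxybenzene-1,3-dicarbaldehyde | COc1cc(OCc2ccccc2)c(C=O)c(CCc2ccc(Cc3ccc(OCc4ccccc4)cc3)c(OCc3ccccc3)c2)c1C=O | intermediate
15 | {4-(benzyloxy)-2-{2-[3-(benzyloxy)-4-[4-(benzyloxy)benzyl]phenyl]ethyl}-6-methoxy-1,3-phenylene}dimethanol | COc1cc(OCc2ccccc2)c(CO)c(CCc2ccc(Cc3ccc(OCc4ccccc4)cc3)c(OCc3ccccc3)c2)c1CO | intermediate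
16 | ring A bis(methyl carbonate) of 15 | COc1cc(OCc2ccccc2)c(COC(=O)OC)c(CCc2ccc(Cc3ccc(OCc4ccccc4)cc3)c(OCc3ccccc3)c2)c1COC(=O)OC | intermediate
17 | 4-(benzyloxy)phenylboronic acid | OB(O)c1ccc(OCc2ccccc2)cc1 | starting material
18 | 1-(benzyloxy)-2,4-bis[4-(benzyloxy)benzyl]-3-{2-[3-(benzyloxy)-4-[4-(benzyloxy)benzyl]phenyl]ethyl}-5-methoxybenzene | COc1cc(OCc2ccccc2)c(Cc2ccc(OCc3ccccc3)cc2)c(CCc2ccc(Cc3ccc(OCc4ccccc4)cc3)c(OCc3ccccc3)c2)c1Cc1ccc(OCc2ccccc2)cc1 | intermediate
19 | 2,4-bis(4-hydroxybenzyl)-3-{2-[3-hydroxy-4-(4-hydroxybenzyl)phenyl]ethyl}-5-methoxyphenol (CNP0207338.0) | COc1cc(O)c(Cc2ccc(O)cc2)c(CCc2ccc(Cc3ccc(O)cc3)c(O)c2)c1Cc1ccc(O)cc1 | target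

Total step count: 12. Longest linear sequence: 9 steps (steps 1, 2, 3, 7, 8, 9, 10, 11, 12; the ring B branch, steps 4 to 6, joins at step 7 and is equally long).

Steps most likely to fail

Step 11. Ionisation at the two benzylic carbons, each flanked by two ortho substituents, may be slow. The benzyl–palladium intermediate may then be captured by methoxide (decarboxylative ether formation), or the boronic acid may be consumed by protodeboronation, leaving singly coupled material. The fallback forms the same two CH2–aryl bonds by carbonyl addition and sets out from dialdehyde 14. Twofold addition of Grignard reagent 8 (THF, 0 °C) should give the bis(diarylmethanol) {4-(benzyloxy)-2-{2-[3-(benzyloxy)-4-[4-(benzyloxy)benzyl]phenyl]ethyl}-6-methoxy-1,3-phenylene}bis{[4-(benzyloxy)phenyl]methanol} F1 as a mixture of diastereomers. Twofold ionic hydrogenation (Et3SiH, TFA, CH2Cl2, 0 °C) then removes both hydroxyl groups and both transient stereocentres and comes back to the route at 18.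

Step 7. Oxidative addition of palladium into the ring A C–Br bonds may compete with that into the ring B bromide, leading to oligomerisation or loss of bromine. The fallback keeps halogen off ring A during the palladium step and sets out from aldehyde 2. Wittig methylenation (Ph3PCH3Br, KOtBu, THF) gives 1-(benzyloxy)-3-methoxy-5-vinylbenzene F2. Hydroboration with 9-BBN gives 9-{2-[3-(benzyloxy)-5-methoxyphenyl]ethyl}-9-borabicyclo[3.3.1]nonane F3. Coupling with 10 (PdCl2(dppf), aq. K3PO4, DMF, 50 °C) gives the halogen-free bibenzyl 1-(benzyloxy)-3-{2-[3-(benzyloxy)-4-[4-(benzyloxy)benzyl]phenyl]ethyl}-5-methoxybenzene F4. Dibromination with NBS (2.0 equiv, MeCN, −10 °C) at C2 and C6 of ring A, the only ring with two oxygen donors, returns to the route at 12. The cost is that NBS must then distinguish ring A from the singly oxygenated rings.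

Step 8. The second bromine–lithium exchange may be incomplete, or the aryllithium may be quenched by proton transfer from benzylic positions, giving mono-formylated or debrominated material. The fallback avoids organolithium chemistry and sets out from dibromide 12. Twofold Suzuki–Miyaura vinylation with potassium vinyltrifluoroborate (Pd(OAc)2, SPhos, K3PO4, toluene/H2O, 90 °C) should give 1-(benzyloxy)-3-{2-[3-(benzyloxy)-4-[4-(benzyloxy)benzyl]phenyl]ethyl}-5-methoxy-2,4-divinylbenzene F5. Lemieux–Johnson cleavage of both vinyl groups (OsO4 cat., NaIO4, 2,6-lutidine, dioxane/H2O) comes back to the route at 14.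

Further compounds
F1 | step 11 | {4-(benzyloxy)-2-{2-[3-(benzyloxy)-4-[4-(benzyloxy)benzyl]phenyl]ethyl}-6-methoxy-1,3-phenylene}bis{[4-(benzyloxy)phenyl]methanol}, mixture of diastereomers | COc1cc(OCc2ccccc2)c(C(O)c2ccc(OCc3ccccc3)cc2)c(CCc2ccc(Cc3ccc(OCc4ccccc4)cc3)c(OCc3ccccc3)c2)c1C(O)c1ccc(OCc2ccccc2)cc1
F2 | step 7 | 1-(benzyloxy)-3-methoxy-5-vinylbenzene | COc1cc(OCc2ccccc2)cc(C=C)c1
F3 | step 7 | 9-{2-[3-(benzyloxy)-5-methoxyphenyl]ethyl}-9-borabicyclo[3.3.1]nonane | COc1cc(OCc2ccccc2)cc(CCB2C3CCCC2CCC3)c1
F4 | step 7 | 1-(benzyloxy)-3-{2-[3-(benzyloxy)-4-[4-(benzyloxy)benzyl]phenyl]ethyl}-5-methoxybenzene | COc1cc(OCc2ccccc2)cc(CCc2ccc(Cc3ccc(OCc4ccccc4)cc3)c(OCc3ccccc3)c2)c1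
F5 | step 8 | 1-(benzyloxy)-3-{2-[3-(benzyloxy)-4-[4-(benzyloxy)benzyl]phenyl]ethyl}-5-methoxy-2,4-divinylbenzene | COc1cc(OCc2ccccc2)c(C=C)c(CCc2ccc(Cc3ccc(OCc4ccccc4)cc3)c(OCc3ccccc3)c2)c1C=C
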